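**Retrosynthetic overview**

1. The target is (S)-16-(4-methyl-2,5-dioxo-2,5-dihydrofuran-3-yl)hexadecan-2-yl acetate. Its only ring, the furan-2,5-dione, is made last, by acid release and spontaneous 5-exo-trig cyclodehydration of a di-tert-butyl (Z)-2-alkyl-3-methylbut-2-enedioate, with the acetate kept.
2. Key disconnection: C5–C6 of the hexadecan-2-yl chain (C2 = acetoxy carbon, C16 = carbon bonded to ring C3). It is formed by anodic decarboxylative radical cross-coupling (mixed Kolbe electrolysis) of (S)-5-acetoxyhexanoic acid with the ω-carboxyundecyl maleate diester, a union of two carbons of like polarity with loss of two CO2.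
3. Enabling feature: C5 and C6 are plain CH2 groups inside the unbranched C3–C16 (CH2)14 tether. C5 is insulated from the stereogenic C2–OAc by C3/C4, and C6 from the ring alkene C3=C4 by ten CH2 groups. Both halves therefore end as unstabilised primary alkyl radicals with no acceptor, leaving group or activated C–H within reach, each available from a carboxylic acid one carbon longer.
4. The (S)-acid comes from (S)-propylene oxide (source of the only stereocentre) by Cu-catalysed butenyl Grignard opening, acetylation in the flask and alkene cleavage. The maleate acid comes from 12-bromododec-1-ene by syn-carbocupration of di-tert-butyl acetylenedicarboxylate with MeI capture (fixes the cis-diester), then hydroboration–oxidation and oxidation to CO2H.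
5. Ring order: no ring exists before the last step; the anhydride ring closes in step 7.

Key step: step 6

Remark on the chemistry: the anhydride is carried as its di-tert-butyl (Z)-diester through the electrolysis, because methanolic carboxylate would open a free dialkylmaleic anhydride; a 2,3-dialkyl-(Z)-butenedioic acid released in acid is assumed to close to the anhydride on concentration, as is general for this class.

**Route**

Step 1
Reactants: 1 (S)-propylene oxide; 2 but-3-en-1-ylmagnesium bromide
Product: 4 (S)-hept-6-en-2-yl acetate, via bromomagnesium (S)-hept-6-en-2-oxide 3 (not isolated)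
Conditions: 2 (1.0 equiv, THF), CuI (5 mol%), −30 °C; 1 (1.2 equiv), −30 → 0 °C; then Ac2O (2 equiv), DMAP (5 mol%), 0 °C → rt; aq. NH4Cl
Reagents that add atoms: acetic anhydride, CC(=O)OC(C)=O
Why: Copper-catalysed Grignard opening of a terminal epoxide is an SN2 attack at the unsubstituted CH2, so the C–O stereocentre of 1 is not touched and is carried over as (S), and the magnesium alkoxide is O-acetylated in the same flask.

Step 2
Reactants: 4 (S)-hept-6-en-2-yl acetate
Product: 6 (S)-5-acetoxyhexanoic acid, via (S)-6-oxohexan-2-yl acetate 5 (not isolated)
Conditions: RuCl3·xH2O (2 mol%), NaIO4 (4.1 equiv), EtOAc/MeCN/H2O, rt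
Reagents that add atoms: sodium periodate, [Na+].[O-]I(=O)(=O)=O; water, O
Why: Ruthenium tetroxide-catalysed oxidative cleavage of a terminal alkene should give the carboxylic acid with one carbon fewer, and the secondary acetate and its stereocentre are inert to this oxidant.

Step 3
Reactants: 7 12-bromododec-1-ene; 8 di-tert-butyl but-2-ynedioate
Product: 12 di-tert-butyl (Z)-2-(dodec-11-en-1-yl)-3-methylbut-2-enedioate, via dodec-11-en-1-ylmagnesium bromide 9 (not isolated), via dodec-11-en-1-ylcopper 10 (not isolated), via alkenylcopper adduct 11 (not isolated)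
Conditions: 7, Mg, THF, rt → 40 °C; CuBr·SMe2 (1.0 equiv), THF/Me2S, −40 °C; 8 (0.9 equiv), −78 °C; MeI (5 equiv), HMPA (or DMPU), −78 °C → rt; aq. NH4Cl/NH3
Reagents that add atoms: methyl iodide, CI
Why: Syn-carbocupration of an acetylenedicarboxylate by a Grignard-derived organocopper at −78 °C, followed by alkylation of the alkenylcopper with retention (tandem vicinal difunctionalisation), should place chain and methyl cis and hence both esters cis (Z), while the remote terminal alkene is not involved.

Step 4
Reactants: 12 di-tert-butyl (Z)-2-(dodec-11-en-1-yl)-3-methylbut-2-enedioate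
Product: 14 di-tert-butyl (Z)-2-(12-hydroxydodecyl)-3-methylbut-2-enedioate, via B-alkyl-9-BBN adduct 13 (not isolated)
Conditions: 9-BBN (1.3 equiv), THF, 0 °C → rt; then NaBO3·4H2O (5 equiv), H2O, rt
Reagents that add atoms: sodium perborate tetrahydrate, O.O.O.O.[Na+].[O-]OB=O
Why: Anti-Markovnikov hydroboration–oxidation, in which 9-BBN should add only to the unhindered terminal alkene and not to the tetrasubstituted electron-poor diester alkene, and perborate should oxidise the C–B bond without harming the tert-butyl esters.

Step 5
Reactants: 14 di-tert-butyl (Z)-2-(12-hydroxydodecyl)-3-methylbut-2-enedioate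
Product: 16 di-tert-butyl (Z)-2-(11-carboxyundecyl)-3-methylbut-2-enedioate, via aldehyde 15 (not isolated)
Conditions: TEMPO (0.2 equiv), PhI(OAc)2 (2.5 equiv), MeCN/H2O (1:1), rt
Reagents that add atoms: water, O
Why: Oxoammonium (TEMPO/PhI(OAc)2) oxidation in aqueous acetonitrile should take the primary alcohol through the aldehyde hydrate to the acid under near-neutral conditions that leave tert-butyl esters and the hindered alkene alone.

Step 6
Reactants: 16 di-tert-butyl (Z)-2-(11-carboxyundecyl)-3-methylbut-2-enedioate; 6 (S)-5-acetoxyhexanoic acid
Product: 17 di-tert-butyl (Z)-2-[(15S)-15-acetoxyhexadecyl]-3-methylbut-2-enedioate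
Conditions: 16 (1 equiv), 6 (5 equiv), NaOMe (5 mol% of total acid), MeOH, undivided cell, smooth Pt anode, steel cathode, constant current ca. 0.2 A cm−2, 30–40 °C, ca. 1.3 F per mol acid, stop at pH 7–8; AcOH quench; chromatography
Reagents that add atoms: none
Why: Mixed Kolbe electrolysis: both carboxylates are oxidised at the platinum anode to acyloxy radicals that lose CO2 at once, and the two primary alkyl radicals (4-acetoxypentyl from 6, the maleate-terminated undecyl radical from 16) combine in the dense radical layer at the electrode to form the C(sp3)–C(sp3) bond between two carbons of like polarity. The closest known reaction type is the Kolbe cross-coupling of ω-functionalised alkanoic acids and diacid half-esters, which tolerates esters, acetates and remote alkenes. No ring is closed and no stereocentre is formed; the (S)-centre of 6 sits three bonds from the radical carbon, where neither β-scission nor a favourable hydrogen shift can reach it (its C–H is in a 1,4-relation), so it should be carried over unchanged. The selectivity needed is cross- over homo-coupling; since radical pairing is statistical, it is secured by the five-fold excess of the short, two-step acid 6, so that most radicals from 16 should meet a radical from 6, and the two symmetrical dimers differ widely in size and polarity from 17. The radical pathway rather than the cation (Hofer–Moest) pathway is favoured by unstabilised primary radicals, smooth platinum, high current density and weakly acidic methanol; the tetrasubstituted diester alkene lies eleven CH2 groups from the radical site and is too hindered to compete as an acceptor, and the steel cathode avoids its hydrogenation.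

Step 7
Reactants: 17 di-tert-butyl (Z)-2-[(15S)-15-acetoxyhexadecyl]-3-methylbut-2-enedioate
Product: 19 (S)-16-(4-methyl-2,5-dioxo-2,5-dihydrofuran-3-yl)hexadecan-2-yl acetate, via (Z)-butenedioic acid 18 (not isolated)
Conditions: TFA/CH2Cl2 (1:1), 0 °C → rt; evaporate, toluene azeotrope, 40 °C
Reagents that add atoms: none
Why: Acidolysis of both tert-butyl esters with loss of isobutene should give the (Z)-2,3-dialkylbutenedioic acid, whose cis carboxyls are held together by the tetrasubstituted alkene and cyclodehydrate to the five-membered anhydride (5-exo-trig acyl substitution), while the secondary acetate and its stereocentre are stable to TFA.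

**Compound list**

1 | (S)-propylene oxide [(S)-2-methyloxirane] | C[C@H]1CO1 | starting material
2 | but-3-en-1-ylmagnesium bromide | C=CCC[Mg]Br | starting material
3 | bromomagnesium (S)-hept-6-en-2-oxide | C[C@H](O[Mg]Br)CCCC=C | intermediate
4 | (S)-hept-6-en-2-yl acetate | CC(=O)O[C@@H](C)CCCC=C | intermediate
5 | (S)-6-oxohexan-2-yl acetate | CC(=O)O[C@@H](C)CCCC=O | intermediate
6 | (S)-5-acetoxyhexanoic acid | CC(=O)O[C@@H](C)CCCC(=O)O | intermediate
7 | 12-bromododec-1-ene | C=CCCCCCCCCCCBr | starting material
8 | di-tert-butyl but-2-ynedioate (di-tert-butyl acetylenedicarboxylate) | CC(C)(C)OC(=O)C#CC(=O)OC(C)(C)C | starting material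
9 | dodec-11-en-1-ylmagnesium bromide | C=CCCCCCCCCCC[Mg]Br | intermediate
10 | dodec-11-en-1-ylcopper (as its SMe2/MgBr2 complex) | C=CCCCCCCCCCC[Cu] | intermediate
11 | alkenylcopper adduct, di-tert-butyl (E)-2-cuprio-3-(dodec-11-en-1-yl)but-2-enedioate (copper cis to the chain) | C=CCCCCCCCCCC/C(C(=O)OC(C)(C)C)=C(\[Cu])C(=O)OC(C)(C)C | intermediate
12 | di-tert-butyl (Z)-2-(dodec-11-en-1-yl)-3-methylbut-2-enedioate | C=CCCCCCCCCCC/C(C(=O)OC(C)(C)C)=C(\C)C(=O)OC(C)(C)C | intermediate
13 | B-alkyl-9-BBN adduct, di-tert-butyl (Z)-2-[12-(9-borabicyclo[3.3.1]nonan-9-yl)dodecyl]-3-methylbut-2-enedioate | B1(C2CCCC1CCC2)CCCCCCCCCCCC/C(C(=O)OC(C)(C)C)=C(\C)C(=O)OC(C)(C)C | intermediate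
14 | di-tert-butyl (Z)-2-(12-hydroxydodecyl)-3-methylbut-2-enedioate | OCCCCCCCCCCCC/C(C(=O)OC(C)(C)C)=C(\C)C(=O)OC(C)(C)C | intermediate
15 | di-tert-butyl (Z)-2-methyl-3-(12-oxododecyl)but-2-enedioate | O=CCCCCCCCCCCC/C(C(=O)OC(C)(C)C)=C(\C)C(=O)OC(C)(C)C | intermediate
16 | di-tert-butyl (Z)-2-(11-carboxyundecyl)-3-methylbut-2-enedioate | OC(=O)CCCCCCCCCCC/C(C(=O)OC(C)(C)C)=C(\C)C(=O)OC(C)(C)C | intermediate
17 | di-tert-butyl (Z)-2-[(15S)-15-acetoxyhexadecyl]-3-methylbut-2-enedioate | CC(=O)O[C@@H](C)CCCCCCCCCCCCCC/C(C(=O)OC(C)(C)C)=C(\C)C(=O)OC(C)(C)C | intermediate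
18 | (Z)-2-[(15S)-15-acetoxyhexadecyl]-3-methylbut-2-enedioic acid | CC(=O)O[C@@H](C)CCCCCCCCCCCCCC/C(C(=O)O)=C(\C)C(=O)O | intermediate
19 | (S)-16-(4-methyl-2,5-dioxo-2,5-dihydrofuran-3-yl)hexadecan-2-yl acetate | CC(=O)O[C@@H](C)CCCCCCCCCCCCCCC1=C(C)C(=O)OC1=O | target

**Step count**

Total: 7 steps. Longest linear sequence: 5 steps (steps 3, 4, 5, 6, 7 from 7 and 8); the other branch is steps 1 and 2.

**Steps most likely to fail, with fallbacks**

Step 6. The risks are statistical radical pairing that diverts material into the symmetrical dimers, passivation of the anode, and over-oxidation of the radicals to cations that are trapped by methanol or lose a proton. The fallback forms the same C5–C6 bond by olefin cross-metathesis and hydrogenation. It sets out from 12, the terminal-alkene diester of step 3. The partner is (S)-hex-5-en-2-yl acetate F1, obtained by acetylation (Ac2O, pyridine) of commercial (S)-hex-5-en-2-ol. Cross-metathesis of 12 with F1 (3 equiv, second-generation Grubbs catalyst, CH2Cl2, 40 °C) should give di-tert-butyl (Z)-2-[(11E,15S)-15-acetoxyhexadec-11-en-1-yl]-3-methylbut-2-enedioate F2, with the tetrasubstituted diester alkene inert to the catalyst; the geometry of the new alkene is immaterial. Hydrogenation of the disubstituted alkene only (H2, RhCl(PPh3)3, benzene/EtOH) comes back to the route at 17, which goes on to step 7.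

Step 3. The risks are geometric isomerisation of the alkenylcopper before it is alkylated, which would give the trans-diester that cannot close to the anhydride, and sluggish capture by methyl iodide, which would leave the methyl-free adduct after protonation. The fallback brings the methyl group in by palladium-catalysed cross-coupling at an isolated alkenyl iodide instead of by alkylation of the organocopper. It sets out from alkenylcopper 11, generated as in step 3. Quenching at −78 °C with iodine, which is fast and stereoretentive, should give di-tert-butyl (E)-2-(dodec-11-en-1-yl)-3-iodobut-2-enedioate F3, whose geometry can be checked before going on. Negishi coupling with methylzinc chloride (Pd(PPh3)4 cat., THF, rt to 50 °C) with retention comes back to the route at 12.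

Step 1. The risks are loss of regiocontrol or halohydrin formation in the epoxide opening, and acylation of unconsumed Grignard reagent during the in-flask acetylation. The fallback creates the stereocentre by enzymatic ketone reduction instead of taking it from the epoxide. It sets out from 2, which is acylated with N-methoxy-N-methylacetamide (THF, 0 °C) to hept-6-en-2-one F4. Reduction with an (S)-selective (Prelog-type) alcohol dehydrogenase, with NAD(P)H recycled by propan-2-ol, should give (S)-hept-6-en-2-ol F5. Acetylation (Ac2O, pyridine, DMAP) comes back to the route at 4.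

**Further compounds**

F1 | step 6 | (S)-hex-5-en-2-yl acetate | CC(=O)O[C@@H](C)CCC=C
F2 | step 6 | di-tert-butyl (Z)-2-[(11E,15S)-15-acetoxyhexadec-11-en-1-yl]-3-methylbut-2-enedioate | CC(=O)O[C@@H](C)CC/C=C/CCCCCCCCCC/C(C(=O)OC(C)(C)C)=C(\C)C(=O)OC(C)(C)C
F3 | step 3 | di-tert-butyl (E)-2-(dodec-11-en-1-yl)-3-iodobut-2-enedioate | C=CCCCCCCCCCC/C(C(=O)OC(C)(C)C)=C(\I)C(=O)OC(C)(C)C
F4 | step 1 | hept-6-en-2-one | CC(=O)CCCC=C
F5 | step 1 | (S)-hept-6-en-2-ol | C[C@H](O)CCCC=C
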